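Labels: ring A = vanillic acid ring, ring B = syringyl ring, C7 = ketone carbon on ring B, C8 = stereocentre bearing the ring A oxygen, C9 = CH2OH carbon.
Enabling feature: C8–H and C9–OH lie alpha and beta to the C7 ketone, which is water added across a terminal C8=C9 alkene. The target therefore maps onto a 2-(ring A-oxy) aryl vinyl ketone.
Cuts: C9–O back to C9–B; C9–B together with C8–H back to the enone; C8=C9 back to an aryloxymethyl ketone plus a one-carbon Mannich unit; C8–O(ring A) back to a phenacyl bromide and a phenol.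
Forward: both rings are bought (acetosyringone, vanillic acid) and no ring is formed. The chain is joined in the order C8–O(ring A), C8=C9, C9–B with C8–H, C9–O, and one acid step then frees the phenol and the acid.
Stereochemistry: (R)-C8, the only stereocentre, comes from protonation of a copper enolate inside a chiral bisphosphine. All later steps run at neutral or acidic pH because C8–H is acidic.

Key step: step 6

Assumption: the sense of induction of the enolate protonation cannot be predicted from close analogy. DTBM-SEGPHOS, 5,5'-bis[bis(3,5-di-tert-butyl-4-methoxyphenyl)phosphino]-4,4'-bi-1,3-benzodioxole, is equally available as either enantiomer, and the one that delivers the (R)-configured product is to be chosen from the result of a first run.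

Step 1
Reactants: 1 acetosyringone, 1-(4-hydroxy-3,5-dimethoxyphenyl)ethan-1-one
Product: 2 1-[3,5-dimethoxy-4-(methoxymethoxy)phenyl]ethan-1-one
Conditions: MOMCl, iPr2NEt, CH2Cl2, 0 °C to rt
Reagents that add atoms: chloromethyl methyl ether, COCCl
Why: O-alkylation of the acidic para-acyl phenol (MOM protection) should be clean, and the acetal shields the phenol from base, copper alkoxide and peroxide yet falls off with acid at the end.

Step 2
Reactants: 2 1-[3,5-dimethoxy-4-(methoxymethoxy)phenyl]ethan-1-one
Product: 4 2-bromo-1-[3,5-dimethoxy-4-(methoxymethoxy)phenyl]ethan-1-one, via trimethylsilyl enol ether 3 (not isolated)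
Conditions: Me3SiCl, LiN(SiMe3)2 (internal quench), THF, −78 to 0 °C; then NBS, −78 to 0 °C
Reagents that add atoms: N-bromosuccinimide, O=C1CCC(=O)N1Br; chlorotrimethylsilane, C[Si](C)(C)Cl (its silyl group is found in 3 only)
Why: Enol silylation followed by electrophilic bromination of the silyl enol ether should give the monobromide without releasing HBr, so the MOM acetal is never exposed to strong acid.

Step 3
Reactants: 5 vanillic acid, 4-hydroxy-3-methoxybenzoic acid
Product: 6 tert-butyl 4-hydroxy-3-methoxybenzoate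
Conditions: Me2NCH(OtBu)2, toluene, 80 °C
Reagents that add atoms: N,N-dimethylformamide di-tert-butyl acetal, CN(C)C(OC(C)(C)C)OC(C)(C)C
Why: In esterification with a formamide acetal the carboxylic acid protonates the acetal and the carboxylate captures the tert-butyl group, while the much less acidic phenol should stay free.

Step 4
Reactants: 4 2-bromo-1-[3,5-dimethoxy-4-(methoxymethoxy)phenyl]ethan-1-one; 6 tert-butyl 4-hydroxy-3-methoxybenzoate
Product: 7 tert-butyl 4-{2-[3,5-dimethoxy-4-(methoxymethoxy)phenyl]-2-oxoethoxy}-3-methoxybenzoate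
Conditions: K2CO3, acetone, reflux
Reagents that add atoms: none
Why: Williamson ether synthesis (SN2 of the phenoxide on a very reactive phenacyl bromide) is the standard entry to aryloxymethyl aryl ketones and forms the C8–O(ring A) bond.

Step 5
Reactants: 7 tert-butyl 4-{2-[3,5-dimethoxy-4-(methoxymethoxy)phenyl]-2-oxoethoxy}-3-methoxybenzoate
Product: 9 tert-butyl 4-({3-[3,5-dimethoxy-4-(methoxymethoxy)phenyl]-3-oxoprop-1-en-2-yl}oxy)-3-methoxybenzoate, via Mannich base 8 (not isolated)
Conditions: CH2(NMe2)2, Ac2O, DMF, BHT (trace), 0 to 40 °C; cold aq NaHCO3 work-up, Et3N-deactivated silica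
Reagents that add atoms: bis(dimethylamino)methane, CN(C)CN(C)C
Why: In this Mannich methylenation the aminal and acetic anhydride generate the dimethylmethyleneiminium ion in the flask, the readily enolised ketone adds to it at C8 to give 8, and acetylation of the amine lets it leave by E1cB elimination, a sequence long used on aryl alkyl ketones under nearly neutral conditions that spare the MOM acetal, the tert-butyl ester and the new enol ether.

Step 6
Reactants: 9 tert-butyl 4-({3-[3,5-dimethoxy-4-(methoxymethoxy)phenyl]-3-oxoprop-1-en-2-yl}oxy)-3-methoxybenzoate; 10 bis(pinacolato)diboron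
Product: 11 tert-butyl 4-({(2R)-1-[3,5-dimethoxy-4-(methoxymethoxy)phenyl]-1-oxo-3-(4,4,5,5-tetramethyl-1,3,2-dioxaborolan-2-yl)propan-2-yl}oxy)-3-methoxybenzoate
Conditions: CuCl (5 mol %), DTBM-SEGPHOS (6 mol %, the enantiomer that gives (R)-11), NaOtBu (5 mol %), 10 (1.1 equiv), MeOH (2 equiv), THF, −40 °C; AcOH quench at −40 °C, short silica plug
Reagents that add atoms: bis(pinacolato)diboron 10, CC1(C)OB(OC1(C)C)B1OC(C)(C)C(C)(C)O1
Why: Proposed new method: CuCl, NaOtBu and the bisphosphine give a ligated monovalent copper tert-butoxide that exchanges with 10 to a copper boryl; this adds 1,4 to enone 9, placing boron on C9 and copper on the C7/C8 enolate, and methanol then protonates C8 inside the ligand pocket, releasing 11 and a copper methoxide that re-enters the cycle. The closest known reaction types are the copper-catalysed asymmetric beta-borylation of enones and the conjugate borylation with enantioselective protonation of 2-amido acrylates, whereas a 2-aryloxy aryl vinyl ketone has not been shown in such a protonation. No ring is closed. The single new stereocentre, (R)-C8, is controlled by the chiral bisphosphine, which shields one enolate face, aided by the single enolate geometry expected from five-membered chelation of copper between the enolate oxygen and the ring A ether oxygen. Regioselectivity (C9 rather than C7) is secured by the polarised, unhindered terminal CH2 of the aryl vinyl ketone, and the tert-butyl ester and MOM acetal are inert to copper boryl species. Configurational integrity requires the absence of free alkoxide, which is why NaOtBu only matches CuCl, the temperature is low and the mixture is acidified before warming.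

Step 7
Reactants: 11 tert-butyl 4-({(2R)-1-[3,5-dimethoxy-4-(methoxymethoxy)phenyl]-1-oxo-3-(4,4,5,5-tetramethyl-1,3,2-dioxaborolan-2-yl)propan-2-yl}oxy)-3-methoxybenzoate
Product: 13 tert-butyl 4-({(2R)-1-[3,5-dimethoxy-4-(methoxymethoxy)phenyl]-3-hydroxy-1-oxopropan-2-yl}oxy)-3-methoxybenzoate, via pinacol borate ester 12 (not isolated)
Conditions: 30% aq H2O2, NaH2PO4/Na2HPO4 buffer (pH 7), THF, 0 °C
Reagents that add atoms: hydrogen peroxide, OO
Why: In this boronic ester oxidation hydroperoxide adds to boron and C9 migrates from boron to oxygen to give 12, which hydrolyses to the alcohol; C8 takes no part, and neutral buffer at 0 °C should keep enolisation, retro-aldol cleavage and dehydration slower than the oxidation.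

Step 8
Reactants: 13 tert-butyl 4-({(2R)-1-[3,5-dimethoxy-4-(methoxymethoxy)phenyl]-3-hydroxy-1-oxopropan-2-yl}oxy)-3-methoxybenzoate
Product: 14 4-{[(2R)-3-hydroxy-1-(4-hydroxy-3,5-dimethoxyphenyl)-1-oxopropan-2-yl]oxy}-3-methoxybenzoic acid (target)
Conditions: TFA/CH2Cl2/H2O (10:10:1), 0 °C to rt; co-evaporation with toluene then MeOH; reverse-phase chromatography with acidic eluent
Reagents that add atoms: none
Why: One acidolysis removes the tert-butyl ester (E1 loss of isobutene) and hydrolyses the MOM acetal, water traps the cations, and acid-catalysed enolisation of the aryl ketone is slow at this temperature, so C8 should keep its configuration.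

Compound list
1 | acetosyringone | CC(=O)c1cc(OC)c(O)c(OC)c1 | starting material
2 | 1-[3,5-dimethoxy-4-(methoxymethoxy)phenyl]ethan-1-one | CC(=O)c1cc(OC)c(OCOC)c(OC)c1 | intermediate
3 | {1-[3,5-dimethoxy-4-(methoxymethoxy)phenyl]ethenyl}oxy(trimethyl)silane (not isolated) | C=C(O[Si](C)(C)C)c1cc(OC)c(OCOC)c(OC)c1 | intermediate
4 | 2-bromo-1-[3,5-dimethoxy-4-(methoxymethoxy)phenyl]ethan-1-one | BrCC(=O)c1cc(OC)c(OCOC)c(OC)c1 | intermediate
5 | vanillic acid | COc1cc(C(=O)O)ccc1O | starting material
6 | tert-butyl 4-hydroxy-3-methoxybenzoate | COc1cc(C(=O)OC(C)(C)C)ccc1O | intermediate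
7 | tert-butyl 4-{2-[3,5-dimethoxy-4-(methoxymethoxy)phenyl]-2-oxoethoxy}-3-methoxybenzoate | COc1cc(C(=O)OC(C)(C)C)ccc1OCC(=O)c1cc(OC)c(OCOC)c(OC)c1 | intermediate
8 | racemic tert-butyl 4-({1-[3,5-dimethoxy-4-(methoxymethoxy)phenyl]-3-(dimethylamino)-1-oxopropan-2-yl}oxy)-3-methoxybenzoate (not isolated) | COc1cc(C(=O)OC(C)(C)C)ccc1OC(CN(C)C)C(=O)c1cc(OC)c(OCOC)c(OC)c1 | intermediate
9 | tert-butyl 4-({3-[3,5-dimethoxy-4-(methoxymethoxy)phenyl]-3-oxoprop-1-en-2-yl}oxy)-3-methoxybenzoate | COc1cc(C(=O)OC(C)(C)C)ccc1OC(=C)C(=O)c1cc(OC)c(OCOC)c(OC)c1 | intermediate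
10 | bis(pinacolato)diboron | CC1(C)OB(OC1(C)C)B1OC(C)(C)C(C)(C)O1 | starting material
11 | tert-butyl 4-({(2R)-1-[3,5-dimethoxy-4-(methoxymethoxy)phenyl]-1-oxo-3-(4,4,5,5-tetramethyl-1,3,2-dioxaborolan-2-yl)propan-2-yl}oxy)-3-methoxybenzoate | COc1cc(C(=O)OC(C)(C)C)ccc1O[C@H](CB1OC(C)(C)C(C)(C)O1)C(=O)c1cc(OC)c(OCOC)c(OC)c1 | intermediate
12 | tert-butyl 4-({(2R)-1-[3,5-dimethoxy-4-(methoxymethoxy)phenyl]-1-oxo-3-[(4,4,5,5-tetramethyl-1,3,2-dioxaborolan-2-yl)oxy]propan-2-yl}oxy)-3-methoxybenzoate (not isolated) | COc1cc(C(=O)OC(C)(C)C)ccc1O[C@H](COB1OC(C)(C)C(C)(C)O1)C(=O)c1cc(OC)c(OCOC)c(OC)c1 | intermediate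
13 | tert-butyl 4-({(2R)-1-[3,5-dimethoxy-4-(methoxymethoxy)phenyl]-3-hydroxy-1-oxopropan-2-yl}oxy)-3-methoxybenzoate | COc1cc(C(=O)OC(C)(C)C)ccc1O[C@H](CO)C(=O)c1cc(OC)c(OCOC)c(OC)c1 | intermediate
14 | 4-{[(2R)-3-hydroxy-1-(4-hydroxy-3,5-dimethoxyphenyl)-1-oxopropan-2-yl]oxy}-3-methoxybenzoic acid | COc1cc(C(=O)O)ccc1O[C@H](CO)C(=O)c1cc(OC)c(O)c(OC)c1 | target

Total step count: 8. Longest linear sequence: 7 (steps 1, 2, 4, 5, 6, 7, 8 from acetosyringone; step 3 is the side branch).

Steps most likely to fail

Step 6. The enolate protonation may show poor facial selectivity, either because part of the enolate is handed over to boron and protonated outside the ligand sphere or because two enolate geometries take part. The product may also epimerise under copper alkoxide, and methanol addition or polymerisation may consume the acceptor.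
- The fallback sets out from 6 and returns at 13. It replaces catalysis by auxiliary control and uses only known reaction types.
- Syringaldehyde is MOM-protected as in step 1 to 3,5-dimethoxy-4-(methoxymethoxy)benzaldehyde F1.
- Phenol 6 is alkylated with commercial (S)-4-benzyl-3-(chloroacetyl)oxazolidin-2-one (K2CO3, NaI, acetone) to the N-(aryloxyacetyl)oxazolidinone F2.
- An Evans syn aldol reaction of F2 with F1 (Bu2BOTf, Et3N, CH2Cl2, −78 °C) should give the (2S,3R)-aldol imide F3, in which the (4S)-benzyl auxiliary fixes C8 in the spatial arrangement of the target.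
- LiBH4 (THF, one equivalent of water, 0 °C) removes the auxiliary reductively, without touching the tert-butyl ester, to give the (7R,8R)-1,3-diol F4.
- DDQ (CH2Cl2, rt) oxidises only the electron-rich benzylic C7 alcohol to deliver 13.
- The same material would serve as a configurational reference for the catalytic route.

Step 7. The oxidation may be accompanied by epimerisation at C8, retro-aldol loss of the C9 carbon, dehydration back to the acceptor, or 1,2-elimination of boron and the ring A aryloxide from the peroxide ate complex.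
- The fallback sets out from 11 and returns at 13. It removes the ketone before boron is touched.
- Luche reduction (NaBH4, CeCl3·7H2O, MeOH, −78 °C) gives the (8R)-configured gamma-boryl benzylic alcohol F5 as a mixture of C7 epimers, in which C8–H is no longer acidic.
- Ordinary NaBO3·4H2O oxidation (THF/H2O, rt) then gives the (8R)-1,3-diol F6 as a mixture of C7 epimers.
- Selective benzylic oxidation with DDQ (CH2Cl2, rt) erases C7 and gives 13.

Step 5. Elimination of the amine may stay incomplete, amine may re-add to the acceptor, the captodative alkene may polymerise or dimerise at the temperature needed, and the enol ether may hydrolyse during work-up.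
- The fallback sets out from 7 and returns at 9. It builds C9 by an aldol reaction instead of a Mannich reaction.
- Hydroxymethylation with aqueous formaldehyde (K2CO3, dioxane, rt), a routine reaction of aryloxymethyl aryl ketones, gives the racemic hydroxymethyl ketone F7.
- MsCl and Et3N (CH2Cl2, 0 °C) convert it into the racemic mesylate F8, which undergoes E1cB elimination in the same flask to 9.

Further compounds
F1 | step 6 | 3,5-dimethoxy-4-(methoxymethoxy)benzaldehyde | O=Cc1cc(OC)c(OCOC)c(OC)c1
F2 | step 6 | tert-butyl 4-{2-[(4S)-4-benzyl-2-oxo-1,3-oxazolidin-3-yl]-2-oxoethoxy}-3-methoxybenzoate | COc1cc(C(=O)OC(C)(C)C)ccc1OCC(=O)N1[C@@H](Cc2ccccc2)COC1=O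
F3 | step 6 | tert-butyl 4-({(2S,3R)-1-[(4S)-4-benzyl-2-oxo-1,3-oxazolidin-3-yl]-3-[3,5-dimethoxy-4-(methoxymethoxy)phenyl]-3-hydroxy-1-oxopropan-2-yl}oxy)-3-methoxybenzoate | COc1cc(C(=O)OC(C)(C)C)ccc1O[C@@H]([C@H](O)c1cc(OC)c(OCOC)c(OC)c1)C(=O)N1[C@@H](Cc2ccccc2)COC1=O
F4 | step 6 | tert-butyl 4-({(1R,2R)-1-[3,5-dimethoxy-4-(methoxymethoxy)phenyl]-1,3-dihydroxypropan-2-yl}oxy)-3-methoxybenzoate | COc1cc(C(=O)OC(C)(C)C)ccc1O[C@@H]([C@H](O)c1cc(OC)c(OCOC)c(OC)c1)CO
F5 | step 7 | tert-butyl 4-({(2R)-1-[3,5-dimethoxy-4-(methoxymethoxy)phenyl]-1-hydroxy-3-(4,4,5,5-tetramethyl-1,3,2-dioxaborolan-2-yl)propan-2-yl}oxy)-3-methoxybenzoate, C7 epimers | COc1cc(C(=O)OC(C)(C)C)ccc1O[C@H](CB1OC(C)(C)C(C)(C)O1)C(O)c1cc(OC)c(OCOC)c(OC)c1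
F6 | step 7 | tert-butyl 4-({(2R)-1-[3,5-dimethoxy-4-(methoxymethoxy)phenyl]-1,3-dihydroxypropan-2-yl}oxy)-3-methoxybenzoate, C7 epimers | COc1cc(C(=O)OC(C)(C)C)ccc1O[C@H](CO)C(O)c1cc(OC)c(OCOC)c(OC)c1
F7 | step 5 | racemic tert-butyl 4-({1-[3,5-dimethoxy-4-(methoxymethoxy)phenyl]-3-hydroxy-1-oxopropan-2-yl}oxy)-3-methoxybenzoate | COc1cc(C(=O)OC(C)(C)C)ccc1OC(CO)C(=O)c1cc(OC)c(OCOC)c(OC)c1
F8 | step 5 | racemic tert-butyl 4-({1-[3,5-dimethoxy-4-(methoxymethoxy)phenyl]-3-(methanesulfonyloxy)-1-oxopropan-2-yl}oxy)-3-methoxybenzoate | COc1cc(C(=O)OC(C)(C)C)ccc1OC(COS(C)(=O)=O)C(=O)c1cc(OC)c(OCOC)c(OC)c1
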